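The beta flask at 76 °C climbed faster than the theta flask at 70 °C, with 58.2% target against 40.5% at 80.0 min, yet at 300 min the two stood level at 60.2% and 59.6%, and two chemists read that level differently.

| setting | theta | beta | flask |
|---|---|---|---|
| starting material | 0.14 M | 0.14 M | 0.14 M |
| partner | 0.084 M | 0.084 M | 0.0840 M |
| free catalyst | 0.74 mM | 0.74 mM | 0.74 mM |
| impurity | 0.27 mM | 0.27 mM | 0.27 mM |
| temperature | 70 °C | 76 °C | 70 °C |
| remark | the very flask that is asked about, followed so far | run made earlier |  |
| time |  |  | 10 h |

| run | time / min | target / % | starting material / % |
|---|---|---|---|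
| theta | 25.0 | 14.7 | 84.4 |
| theta | 80.0 | 40.5 | 59.6 |
| theta | 120 | 55.3 | 43.7 |
| theta | 180 | 60.1 | 40.1 |
| theta | 300 | 59.6 | 39.6 |
| theta | 360 | 59.3 | 39.4 |
| beta | 25.0 | 21.9 | 77.2 |
| beta | 80.0 | 58.2 | 40.1 |
| beta | 120 | 60.2 | 39.5 |
| beta | 180 | 59.9 | 39.5 |
| beta | 300 | 60.2 | 38.9 |
| beta | 360 | 60.4 | 39.8 |

(readings scatter by 0.3 percentage points)

- removed target is counted in
- additions bring no volume worth counting

1. target, in percent of the starting material first charged, at 10 h
2. what to do for the largest gain in target; "none" if nothing gains more than 2 percentage points (midnight / autumn / winter / spring / dawn / none)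
3. target present, with what was taken out counted in, in percent of the starting material first charged, after midnight
4. target present, with what was taken out counted in, in percent of the starting material first charged, after spring

- midnight: at 10 h add partner, 50.0% of the amount charged, then wait 5.0 h
- autumn: at 10 h take out 90% of the target then present, then wait 5.0 h
- winter: at 10 h raise the temperature by 25 K, then wait 5.0 h
- spring: change nothing and wait 5.0 h more
- dawn: at 10 h add free catalyst, 100% of the amount charged, then wait 5.0 h

The first chemist holds that the catalyst has died, since the theta flask went from 55.3% at 120 min to 60.1% at 180 min and then stayed flat, which looks to her like a sudden end to the catalyst in a flask charged with impurity; on her view dawn is the move, and midnight leaves the target near the plateau. The second chemist reckons 60.0% as the partner ceiling, [partner] charged over [starting material] charged, which is the target, in percent of the starting material charged, that the limiting reagent can make at one partner per target. He notes that the late readings of both runs lie close to this figure, and that at one impurity per catalyst the impurity charged amounts to 36.5% of the catalyst charged, not the whole of it. By his reckoning midnight lifts the ceiling to 90.0%.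

The forecast takes his side, with 60% at 10 h, midnight as the best move, 89.5% after midnight, a little below that raised ceiling, and 59.9% after spring, saying of the partner that “it has simply run out; this is not equilibrium or catalyst death”.

The simulation gives 60.0% at 10 h, midnight as the best move with a gain of 30 percentage points, 90.0% after midnight, which meets the raised ceiling, and 60.0% after spring, while dawn gains 0 points.

    catalyst intermediate B → catalyst intermediate C (k = 1.50 min⁻¹, Ea = 82.0 kJ mol⁻¹)
    2 starting material → self-condensation product (k = 1.20 × 10⁻⁴ M⁻¹ min⁻¹, Ea = 108 kJ mol⁻¹)
    2 catalyst intermediate C → spent catalyst B (k = 14.0 M⁻¹ min⁻¹, Ea = 66.0 kJ mol⁻¹)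
    free catalyst + impurity → spent catalyst A (k = 1500 M⁻¹ min⁻¹, Ea = 47.0 kJ mol⁻¹)
    catalyst intermediate C → free catalyst + target (k = 9.20 min⁻¹, Ea = 80.0 kJ mol⁻¹)
    starting material + free catalyst ⇌ catalyst intermediate A (K = 260 M⁻¹, k = 330 M⁻¹ min⁻¹, Ea = 35.0 kJ mol⁻¹, ΔH = −50.0 kJ mol⁻¹)
    partner + catalyst intermediate A → catalyst intermediate B (k = 3400 M⁻¹ min⁻¹, Ea = 55.0 kJ mol⁻¹)
    (constants at 70 °C)

The flask stops because of the falling level of partner: 0% of it is free at 600 min, and the same flask without that fall stands at 99.8% instead of 60.0% at 10 h. The first chemist's view has its region in this flask with the wearing away of impurity taken away, where target stands at 44.5% at 10 h, below the partner ceiling, so the wearing away of impurity is a part of what lets the flask reach that ceiling. For the neighbour charged with 0.35 M of starting material the partner ceiling is 24.0%, and that neighbour's computed target is 24.0%.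

The runs come from a simulation with made-up constants; the scatter is artificial.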